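The tetrahydrofuran (O1, C2 aryl, C3 CH2OH, C4 aroyl, C5 H2) is cut at O1–C5. C5 lies β to the aryl ketone carbonyl, the homoenolate position, and O1 is the benzylic oxygen on C2, so both ends can be hidden in a 1-arylcyclopropanol carrying a free benzylic hydroxyl. In one operation a copper-catalysed aerobic ring opening releases the cyclopropane strain, unveils the ketone, makes the cyclopropane CH2 an electrophilic C5 and lets the C2 hydroxyl close the ring, with C4 settling trans by equilibration. The precursor, cyclopropanol 13, comes from a Kulinkovich–Cha coupling of an isovanillate ester with a homoallylic alcohol whose stereocentres (future C2, C3) are set by an Evans syn-aldol reaction.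

Key step: step 8

Remark: TBS = tert-butyldimethylsilyl and Ar = 3-(TBS-oxy)-4-methoxyphenyl. The two cyclopropane stereocentres of 13 are inconsequential, since one becomes the carbonyl carbon and the other the base-equilibrated C4. Compound 13 is therefore carried as a diastereomer mixture and its SMILES leaves these two atoms undefined.

Step 1
Reactants: 1 isovanillin (3-hydroxy-4-methoxybenzaldehyde)
Product: 2 3-(TBS-oxy)-4-methoxybenzaldehyde
Conditions: TBSCl (1.2 equiv), imidazole (2.5 equiv), DMF, rt
Reagents that add atoms: tert-butyldimethylsilyl chloride, CC(C)(C)[Si](C)(C)Cl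
Why: Imidazole-promoted silyl ether formation at the phenol, which masks the oxidisable, acidic OH for the boron, titanium and copper steps and leaves the aldehyde untouched.

Step 2
Reactants: 3 (S)-4-benzyl-1,3-oxazolidin-2-one; 4 (E,E)-crotonic anhydride
Product: 5 (S)-4-benzyl-3-[(E)-but-2-enoyl]-1,3-oxazolidin-2-one
Conditions: LiCl (1.1 equiv), Et3N (1.5 equiv), THF, −20 °C → rt
Reagents that add atoms: none
Why: Lithium chloride/triethylamine-promoted N-acylation of the oxazolidinone by the anhydride, a mild imide formation that avoids strong base and polymerisation of the unsaturated acyl donor.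

Step 3
Reactants: 5 (S)-4-benzyl-3-[(E)-but-2-enoyl]-1,3-oxazolidin-2-one; 2 3-(TBS-oxy)-4-methoxybenzaldehyde
Product: 8 (S)-4-benzyl-3-[(2S,3S)-2-ethenyl-3-hydroxy-3-Ar-propanoyl]-1,3-oxazolidin-2-one, via dibutylboron Z-dienolate 6 (not isolated), via O-dibutylboryl aldolate 7 (not isolated)
Conditions: Bu2BOTf (1.2 equiv), Et3N (1.4 equiv), CH2Cl2, −78 → 0 °C; then 2, −78 → 0 °C; pH 7 buffer, MeOH, H2O2, 0 °C
Reagents that add atoms: dibutylboron triflate, CCCCB(CCCC)OS(=O)(=O)C(F)(F)F (its boryl group stays only in 6 and 7, not in 8)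
Why: Evans boron aldol reaction of a crotonate imide, in which soft enolisation removes a γ-proton to give the Z(O)-dienolate 6 that adds at its α-carbon through a closed Zimmerman–Traxler chair on the face opposite the benzyl group, so that the (S)-auxiliary should give the syn (2S,3S) adduct as it does with propionate imides and aryl aldehydes.

Step 4
Reactants: 8 (S)-4-benzyl-3-[(2S,3S)-2-ethenyl-3-hydroxy-3-Ar-propanoyl]-1,3-oxazolidin-2-one
Product: 9 (1S,2R)-2-ethenyl-1-Ar-propane-1,3-diol
Conditions: LiBH4 (2 equiv), H2O (1 equiv), Et2O, 0 °C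
Reagents that add atoms: none
Why: Reductive cleavage of the imide by borohydride gives the primary alcohol and returns the auxiliary, without enolisation, so the non-conjugated vinyl group and both stereocentres are kept (the 2R descriptor follows only from the changed priority of CH2OH).

Step 5
Reactants: 9 (1S,2R)-2-ethenyl-1-Ar-propane-1,3-diol
Product: 10 (1S,2R)-2-[(TBS-oxy)methyl]-1-Ar-but-3-en-1-ol
Conditions: TBSCl (1.05 equiv), imidazole (2 equiv), CH2Cl2, −20 → 0 °C
Reagents that add atoms: tert-butyldimethylsilyl chloride, CC(C)(C)[Si](C)(C)Cl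
Why: Sterically controlled mono-silylation, since the primary hydroxyl reacts much faster than the hindered secondary benzylic one, which stays free to direct step 7 and to act as the nucleophile in step 8.

Step 6
Reactants: 11 methyl 3-hydroxy-4-methoxybenzoate (methyl isovanillate)
Product: 12 methyl 3-(TBS-oxy)-4-methoxybenzoate
Conditions: TBSCl (1.2 equiv), imidazole (2.5 equiv), DMF, rt
Reagents that add atoms: tert-butyldimethylsilyl chloride, CC(C)(C)[Si](C)(C)Cl
Why: Imidazole-promoted silylation of the phenol, giving the same protecting group as in 10 so that a single final step removes all three.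

Step 7
Reactants: 10 (1S,2R)-2-[(TBS-oxy)methyl]-1-Ar-but-3-en-1-ol; 12 methyl 3-(TBS-oxy)-4-methoxybenzoate (1.5 equiv)
Product: 13 1-Ar-2-[(2R,3S)-1-(TBS-oxy)-3-hydroxy-3-Ar-propan-2-yl]cyclopropan-1-ol (diastereomer mixture at the cyclopropane)
Conditions: ClTi(OiPr)3 (1.0 equiv), cyclohexylmagnesium chloride (4.5 equiv, slow addition), THF, 0 °C → rt
Reagents that add atoms: none
Why: Kulinkovich–Cha hydroxycyclopropanation by ligand exchange, in which the titanium–cyclohexene complex formed from the Grignard reagent exchanges its alkene for the terminal alkene of 10 (assisted by the homoallylic alkoxide), inserts the ester carbonyl and contracts with loss of methoxide to the 1-aryl-2-alkylcyclopropanol, leaving the two chain stereocentres untouched and creating two ring stereocentres that need no control.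

Step 8
Reactants: 13 1-Ar-2-[(2R,3S)-1-(TBS-oxy)-3-hydroxy-3-Ar-propan-2-yl]cyclopropan-1-ol
Product: 15 [(3S,4R,5S)-5-Ar-4-[(TBS-oxy)methyl]oxolan-3-yl](Ar)methanone (all-trans), via α-methylene ketone 14 (not isolated)
Conditions: Cu(OTf)2 (20 mol %), 2,2'-bipyridine (20 mol %), O2 (1 atm), MeCN, 40 °C; then DBU (0.3 equiv), rt
Reagents that add atoms: none
Why: The divalent-copper cyclopropoxide of 13 undergoes strain-driven β-carbon scission of the less substituted C1–CH2 bond, which unveils the aryl ketone and leaves the former cyclopropane CH2 as a primary β-keto alkylcopper (homoenolate) that, after oxidation to trivalent copper, loses β-hydride to give enone 14; the benzylic hydroxyl then adds to the exocyclic methylene and forms the O1–C5 bond, and O2 returns copper to the divalent state (direct C–O reductive elimination from an alkylcopper alkoxide would make the same bond). The closest known reaction type is the copper-catalysed aerobic ring-opening cyclisation of hydroxy-tethered cyclopropanols to 3-acyl tetrahydrofurans, a homoenolate/oxa-Michael sequence. The tetrahydrofuran closes in the 5-endo-trig mode, acceptable for an oxygen nucleophile adding reversibly to an enone whose cyclised form is the more stable. C4 is the only new stereocentre: it is set by enolate protonation and equilibrated by DBU to the 3,4-trans isomer, in which the aroyl group lies opposite the C3 silyloxymethyl group, while C2 and C3 are carried over from 10 and both cyclopropane stereocentres are erased, so the diastereomers of 13 converge. The step needs scission of C1–CH2 and not C1–CH, secured by the preference of copper for the less hindered primary carbon, and attack by the benzylic oxygen alone, secured by silylation of the primary and phenolic hydroxyls.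

Step 9
Reactants: 15 [(3S,4R,5S)-5-Ar-4-[(TBS-oxy)methyl]oxolan-3-yl](Ar)methanone
Product: 16 [(3S,4R,5S)-5-(3-hydroxy-4-methoxyphenyl)-4-(hydroxymethyl)oxolan-3-yl](3-hydroxy-4-methoxyphenyl)methanone (CNP0234761.1)
Conditions: TBAF (4 equiv), AcOH (4 equiv), THF, 0 °C → rt
Reagents that add atoms: none
Why: Fluoride-mediated cleavage of the two aryl silyl ethers and the primary silyl ether, buffered with acetic acid so that the β-alkoxy ketone should not open by retro-oxa-Michael reaction and the all-trans stereotriad stays intact.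

Compound list
1 | isovanillin (3-hydroxy-4-methoxybenzaldehyde) | COc1ccc(C=O)cc1O | starting material
2 | 3-(TBS-oxy)-4-methoxybenzaldehyde | COc1ccc(C=O)cc1O[Si](C)(C)C(C)(C)C | intermediate
3 | (S)-4-benzyl-1,3-oxazolidin-2-one | O=C1N[C@@H](Cc2ccccc2)CO1 | starting material
4 | (E,E)-crotonic anhydride | C/C=C/C(=O)OC(=O)/C=C/C | starting material
5 | (S)-4-benzyl-3-[(E)-but-2-enoyl]-1,3-oxazolidin-2-one | C/C=C/C(=O)N1[C@@H](Cc2ccccc2)COC1=O | intermediate
6 | dibutylboron (Z)-dienolate of 5 (not isolated) | C=C/C=C(\OB(CCCC)CCCC)N1[C@@H](Cc2ccccc2)COC1=O | intermediate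
7 | O-dibutylboryl aldolate of 8 (not isolated) | C=C[C@@H]([C@H](OB(CCCC)CCCC)c1ccc(OC)c(O[Si](C)(C)C(C)(C)C)c1)C(=O)N1[C@@H](Cc2ccccc2)COC1=O | intermediate
8 | (S)-4-benzyl-3-[(2S,3S)-2-ethenyl-3-hydroxy-3-Ar-propanoyl]-1,3-oxazolidin-2-one | C=C[C@@H]([C@H](O)c1ccc(OC)c(O[Si](C)(C)C(C)(C)C)c1)C(=O)N1[C@@H](Cc2ccccc2)COC1=O | intermediate
9 | (1S,2R)-2-ethenyl-1-Ar-propane-1,3-diol | C=C[C@@H]([C@H](O)c1ccc(OC)c(O[Si](C)(C)C(C)(C)C)c1)CO | intermediate
10 | (1S,2R)-2-[(TBS-oxy)methyl]-1-Ar-but-3-en-1-ol | C=C[C@@H]([C@H](O)c1ccc(OC)c(O[Si](C)(C)C(C)(C)C)c1)CO[Si](C)(C)C(C)(C)C | intermediate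
11 | methyl 3-hydroxy-4-methoxybenzoate (methyl isovanillate) | COC(=O)c1ccc(OC)c(O)c1 | starting material
12 | methyl 3-(TBS-oxy)-4-methoxybenzoate | COC(=O)c1ccc(OC)c(O[Si](C)(C)C(C)(C)C)c1 | intermediate
13 | 1-Ar-2-[(2R,3S)-1-(TBS-oxy)-3-hydroxy-3-Ar-propan-2-yl]cyclopropan-1-ol, mixture of cyclopropane diastereomers | COc1ccc(C2(O)CC2[C@H](CO[Si](C)(C)C(C)(C)C)[C@H](O)c3ccc(OC)c(O[Si](C)(C)C(C)(C)C)c3)cc1O[Si](C)(C)C(C)(C)C | intermediate
14 | (3R,4S)-4-hydroxy-2-methylidene-1,4-bis(Ar)-3-[(TBS-oxy)methyl]butan-1-one (not isolated) | COc1ccc(C(=O)C(=C)[C@H](CO[Si](C)(C)C(C)(C)C)[C@H](O)c2ccc(OC)c(O[Si](C)(C)C(C)(C)C)c2)cc1O[Si](C)(C)C(C)(C)C | intermediate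
15 | [(3S,4R,5S)-5-Ar-4-[(TBS-oxy)methyl]oxolan-3-yl](Ar)methanone | COc1ccc(C(=O)[C@@H]2CO[C@H](c3ccc(OC)c(O[Si](C)(C)C(C)(C)C)c3)[C@H]2CO[Si](C)(C)C(C)(C)C)cc1O[Si](C)(C)C(C)(C)C | intermediate
16 | [(3S,4R,5S)-5-(3-hydroxy-4-methoxyphenyl)-4-(hydroxymethyl)oxolan-3-yl](3-hydroxy-4-methoxyphenyl)methanone, CNP0234761.1 | COc1ccc(C(=O)[C@@H]2CO[C@H](c3ccc(OC)c(O)c3)[C@H]2CO)cc1O | target

Total steps: 9. Longest linear sequence: 7 steps (steps 1, 3, 4, 5, 7, 8 and 9, from 1 to 16).

Steps most likely to fail

Step 8 (key step). The ring opening may follow a free-radical course and cut the more substituted cyclopropane bond. The Lewis-acidic copper salt may also ionise or oxidise the electron-rich benzylic alcohol, or the sequence may stall at the open enone. The fallback sets out from 13 and comes back at 15. Electrophilic ring opening with N-bromosuccinimide (CH2Cl2, −20 °C) should place bromine on the less substituted carbon and give (3R,4S)-2-(bromomethyl)-4-hydroxy-1,4-bis(Ar)-3-[(TBS-oxy)methyl]butan-1-one F1. Treatment of F1 with K2CO3 in MeCN should then close the same O1–C5 bond, by elimination to 14 and oxa-Michael addition or by direct displacement, and equilibrate C4 to give 15.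

Step 7. Ligand exchange of the α-branched terminal alkene on titanium may be slow, so that reduction or simple Grignard addition at the aryl ester competes. The fallback sets out from 10 (with aldehyde 2) and comes back at 13, and delivers the acyl group intramolecularly. Pinnick oxidation of 2 (NaClO2, NaH2PO4, 2-methylbut-2-ene, t-BuOH/H2O) should give 3-(TBS-oxy)-4-methoxybenzoic acid F2. Steglich esterification of F2 with 10 (EDC, DMAP, CH2Cl2) should give the homoallyl ester (1S,2R)-2-[(TBS-oxy)methyl]-1-Ar-but-3-en-1-yl 3-(TBS-oxy)-4-methoxybenzoate F3. Treatment of F3 with Ti(OiPr)4 and isopropylmagnesium chloride (2 equiv, Et2O, −50 → 0 °C) should form the titanium–alkene complex, which attacks the tethered ester and then closes onto the released ketone. This tandem intramolecular acyl substitution and carbonyl addition is an isomerisation of F3 to 13.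

Step 3. The dienolate may react at its γ-carbon, or addition to the electron-rich aldehyde may be sluggish and reverse on work-up, with loss of diastereomeric purity. The fallback sets out from 2 and comes back at 9, skipping 5 to 8, and makes no compound outside the list (F0). It is an iridium-catalysed transfer-hydrogenative anti-(hydroxymethyl)allylation of 2 with 4-vinyl-1,3-dioxolan-2-one ([Ir(cod)Cl]2, SEGPHOS, 4-cyano-3-nitrobenzoic acid, isopropanol, THF, 60 °C). This should give the anti diol 9 directly, with the ligand antipode chosen on a model aldehyde to deliver the (1S,2R) isomer.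

Further compounds
F1 | step 8 | (3R,4S)-2-(bromomethyl)-4-hydroxy-1,4-bis(Ar)-3-[(TBS-oxy)methyl]butan-1-one, mixture at C2 | COc1ccc(C(=O)C(CBr)[C@H](CO[Si](C)(C)C(C)(C)C)[C@H](O)c2ccc(OC)c(O[Si](C)(C)C(C)(C)C)c2)cc1O[Si](C)(C)C(C)(C)C
F2 | step 7 | 3-(TBS-oxy)-4-methoxybenzoic acid | COc1ccc(C(=O)O)cc1O[Si](C)(C)C(C)(C)C
F3 | step 7 | (1S,2R)-2-[(TBS-oxy)methyl]-1-Ar-but-3-en-1-yl 3-(TBS-oxy)-4-methoxybenzoate | C=C[C@@H]([C@H](OC(=O)c1ccc(OC)c(O[Si](C)(C)C(C)(C)C)c1)c1ccc(OC)c(O[Si](C)(C)C(C)(C)C)c1)CO[Si](C)(C)C(C)(C)C
F0 | step 3 | none | none
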